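The earlier runs and the new flask are calculated for substances that don't exist; the scatter is artificial.

I counted each flask by one invariant: starting material plus target stayed at the charge, apart from the little that 0.5 mol% of catalyst can hold.

in all of them: free catalyst 0.5 mol%
- maple: starting material 0.60 M; second substrate 2 equiv; temperature 75 °C; run made earlier
- green: starting material 0.40 M; second substrate 2.00 equiv; temperature 75 °C; time 12 h
- ochre: starting material 0.40 M; second substrate 2.00 equiv; temperature 90 °C; time 12 h
- grey: starting material 0.40 M; second substrate 2.00 equiv; temperature 45 °C; time 12 h
- red: starting material 0.40 M; second substrate 2.00 equiv; temperature 60 °C; time 12 h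

maple run (percent of the starting material charged)

| time / h | target / % |
|---|---|
| 0.333 | 3.4 |
| 0.833 | 6.4 |
| 1.50 | 11.7 |
| 2.50 | 17.1 |
| 4.00 | 26.3 |

(readings scatter by 0.5 percentage points)

- the earlier runs were read with a standard deviation of 0.5 percentage points
- on the list of suspects stand: starting material + free catalyst <-> catalyst intermediate A; catalyst intermediate A -> free catalyst + target; second substrate + free catalyst <-> catalyst intermediate B; catalyst intermediate B -> free catalyst + second product; second substrate + catalyst intermediate B -> spent catalyst
- the earlier runs do not show what temperature does; that part of a forecast is a guess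
- no earlier run changes the charge of free catalyst; that part of a forecast is a guess

1. which flask leads in amount of target, in percent of the starting material charged ("all alike" within 1.5 percentage points) (green / ochre / grey / red / all alike)
2. how much target is there at the end, in percent of the starting material charged: green
3. how much target is there at the end, in percent of the starting material charged: ochre
4. how much target is there at the end, in percent of the starting material charged: grey
5. how much target is there at the end, in percent of the starting material charged: red

So one minus the target was the starting material left. From the last maple reading I got k = 0.0763 h⁻¹, the pseudo-first-order constant: the natural log of charge over starting material left, divided by time. While k holds, it joins both ends of a run: early, the target grows as k times time; late, it closes on the charge as one minus exp(−kt).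

Green has the same mol% as maple, so its catalyst concentration is 0.667 of maple's. If k follows that concentration, k gives 45.7% in green. If k instead stays at its maple value, still first order in starting material, it gives 60.0%. I committed to that range. No run showed temperature, so the other flasks were guesses.

The forecast gave green 48%, ochre 72%, grey 11% and red 25%. It guessed 65 kJ/mol, a factor of 2.4 per 15 degrees, and said “Ochre should lead, but faster catalyst death could cap it”.

The flasks gave green 49.7%, ochre 86.0%, grey 4.33% and red 17.2%, and ochre led.

    starting material + free catalyst ⇌ catalyst intermediate A (K = 5.30 M⁻¹, k = 0.0396 M⁻¹ s⁻¹, Ea = 84.0 kJ mol⁻¹, ΔH = 17.0 kJ mol⁻¹)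
    catalyst intermediate A → free catalyst + target (k = 0.550 s⁻¹, Ea = 78.0 kJ mol⁻¹)
    second substrate + free catalyst ⇌ catalyst intermediate B (K = 0.427 M⁻¹, k = 0.827 M⁻¹ s⁻¹, Ea = 52.0 kJ mol⁻¹, ΔH = −6.00 kJ mol⁻¹)
    catalyst intermediate B → free catalyst + second product (k = 0.00322 s⁻¹, Ea = 108 kJ mol⁻¹)
    second substrate + catalyst intermediate B → spent catalyst (k = 6.22 × 10⁻⁵ M⁻¹ s⁻¹, Ea = 104 kJ mol⁻¹)
    (constants at 90 °C)

I put k to use again. Grey gave k = 0.00369 h⁻¹ and red gave 0.0158 h⁻¹, so k rose by a factor of 4.28 between these two flasks, 15 degrees apart, against the forecast's 2.4.

The neighbour is the grey flask run at 20 °C. Carrying the same factor per degree down to that temperature, I got k = 3.27 × 10⁻⁴ h⁻¹, which gives 0.391% target at 12 h. The neighbour gave 0.270%, less than that reckoning.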